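The target is cut at the C4–C8 interflavan bond into a robinetinidol C4 cation equivalent and a gallocatechin nucleophile. Everything rests on how the gallocatechin pyran (ring F: O1, C2, C3, C4, C4a, C8a) is made: it is grown from a 2,3-dihydrobenzofuran. The key step exploits the trans-vicinal O1–C2/C3–O pair of ring F: a benzylic trifluoroacetate ionises with participation of the aryl ether oxygen to an aryloxiranium ion, which reopens at the ring carbon, shifting O1 from C3 to C2 and placing the 3-oxygen, both with inversion. Its precursor is a 2-(α-hydroxybenzyl)-4,6-bis(benzyloxy)-2,3-dihydrobenzofuran, made by 5-exo phenoxide opening of a Shi epoxide.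

Key step: step 6

Remark: positions are given in flavan numbering (upper robinetinidol unit: rings A, B, C; lower gallocatechin unit: rings D, E, F, ring F being its pyran), and the L-fructose-derived enantiomer of the Shi ketone is taken to be at hand (it is prepared from L-sorbose).

Step 1
Reactants: 1 3,4,5-tris(benzyloxy)benzaldehyde
Product: 2 rac-1-[3,4,5-tris(benzyloxy)phenyl]prop-2-en-1-ol
Conditions: CH2=CHMgBr, THF, 0 °C; then aq. NH4Cl
Reagents that add atoms: vinylmagnesium bromide, C=C[Mg]Br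
Why: Grignard 1,2-addition to an aromatic aldehyde should be clean; the carbinol centre is racemic and is erased in step 2, where it becomes a planar cation.

Step 2
Reactants: 2 rac-1-[3,4,5-tris(benzyloxy)phenyl]prop-2-en-1-ol; 3 3,5-bis(benzyloxy)phenol
Product: 4 3,5-bis(benzyloxy)-2-{(2E)-3-[3,4,5-tris(benzyloxy)phenyl]prop-2-en-1-yl}phenol
Conditions: H2SO4 on SiO2 (cat.), CH2Cl2, rt, 3 in excess
Reagents that add atoms: none
Why: Acid-catalysed Friedel–Crafts allylation: 2 ionises to the aryl-stabilised allyl cation, which should be taken up at its unsubstituted terminus by the position of 3 ortho to the free OH (doubly activated and less hindered than the carbon between the two benzyl ethers), giving the conjugated (E)-alkene.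

Step 3
Reactants: 4 3,5-bis(benzyloxy)-2-{(2E)-3-[3,4,5-tris(benzyloxy)phenyl]prop-2-en-1-yl}phenol
Product: 5 triisopropylsilyl ether of 4
Conditions: iPr3SiCl, imidazole, DMF, rt
Reagents that add atoms: triisopropylsilyl chloride, CC(C)[Si](Cl)(C(C)C)C(C)C
Why: Imidazole-promoted O-silylation masks the oxidisable, nucleophilic phenol for the epoxidation; the triisopropylsilyl group is chosen because an aryl silyl ether has to survive pH 10.5 in step 4.

Step 4
Reactants: 5 triisopropylsilyl ether of 4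
Product: 6 (2S,3S)-2-{[2,4-bis(benzyloxy)-6-(triisopropylsilyloxy)phenyl]methyl}-3-[3,4,5-tris(benzyloxy)phenyl]oxirane
Conditions: L-fructose-derived Shi ketone (30 mol%), Oxone (2KHSO5·KHSO4·K2SO4), K2CO3, Bu4NHSO4, aq. Na2B4O7 buffer, MeCN–CH2(OMe)2, 0 °C
Reagents that add atoms: potassium peroxymonosulfate (the oxidant of Oxone; its oxygen is passed on through the dioxirane of the ketone), [K+].[O-]S(=O)(=O)OO
Why: Shi asymmetric epoxidation of a trans-disubstituted styrene-type alkene through the spiro transition state; the D-fructose ketone gives (R,R)-epoxides of this alkene class, so its enantiomer should give the (2S,3S)-epoxide, the single source of both stereocentres of the gallocatechin unit.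

Step 5
Reactants: 6 (2S,3S)-2-{[2,4-bis(benzyloxy)-6-(triisopropylsilyloxy)phenyl]methyl}-3-[3,4,5-tris(benzyloxy)phenyl]oxirane
Product: 8 (S)-[(2R)-4,6-bis(benzyloxy)-2,3-dihydro-1-benzofuran-2-yl][3,4,5-tris(benzyloxy)phenyl]methanol, via tetrabutylammonium phenoxide 7 (not isolated)
Conditions: Bu4NF, THF, 0 °C to rt
Reagents that add atoms: none
Why: Fluoride desilylation frees a phenoxide that should open the epoxide intramolecularly in the 5-exo-tet mode by SN2 attack at the non-benzylic carbon (inversion there, configuration of the benzylic C–O kept), the usual course of base-mediated openings.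

Step 6
Reactants: 8 (S)-[(2R)-4,6-bis(benzyloxy)-2,3-dihydro-1-benzofuran-2-yl][3,4,5-tris(benzyloxy)phenyl]methanol
Product: 12 (2R,3S)-5,7-bis(benzyloxy)-2-[3,4,5-tris(benzyloxy)phenyl]-3,4-dihydro-2H-chromen-3-ol (penta-O-benzylgallocatechin), via benzylic trifluoroacetate 9 (not isolated), via aryloxiranium trifluoroacetate 10 (not isolated), via chroman-3-yl trifluoroacetate 11 (not isolated)
Conditions: (CF3CO)2O, 2,6-lutidine, CH2Cl2, −20 °C; then (CF3)2CHOH–CH2Cl2 (1:4), 0.005 M, 40 °C; then K2CO3, MeOH, 0 °C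
Reagents that add atoms: trifluoroacetic anhydride (its trifluoroacetate returns one oxygen, which ends as the 3-OH), O=C(OC(=O)C(F)(F)F)C(F)(F)F
Why: Proposed new method: the benzylic trifluoroacetate 9 should ionise with anti-periplanar participation of the ring oxygen O1 (3-exo-tet closure, inversion at the carbinol carbon) to the trans aryloxiranium ion 10, and trifluoroacetate then reopens 10 either at the benzylic carbon (back to 9, reversible) or at the former furan carbon (SN2, inversion), the latter turning the five-membered ring into the pyran of 11 without a new cyclisation, since ring F arises by cleavage of the old O1–C bond of the bicyclic ion. The closest known reaction types are the zinc acetate-mediated ring expansion of 2-(1-sulfonyloxyalkyl)tetrahydrofurans to 3-acetoxytetrahydropyrans through bicyclic oxiranium ions and the trifluoroacetic anhydride-mediated ring expansion of prolinols to piperidin-3-ols through aziridinium ions under thermodynamic control; the same aryloxiranium ion is the accepted intermediate of the reverse, kinetically controlled ring contraction of trans-flavan-3-yl sulfonates. No stereocentre is made from a prochiral atom: C2 of the flavan is fixed by inversion at the carbinol carbon of 8 and C3 by inversion at C2 of the dihydrobenzofuran, so both are relayed from the (2S,3S)-epoxide 6 and should come out (2R,3S). The selectivity needed is capture at the ring carbon instead of the benzylic carbon; it should be secured by thermodynamic control, because 9 re-ionises in the ionising solvent whereas 11 is a secondary, non-benzylic ester in a less strained ring with both substituents equatorial, which is also why the 2,3-trans isomer would still prevail if 10 opened to a free benzylic cation. High dilution and the absence of strong acid are meant to hold back Friedel–Crafts capture by ring D and a hydride shift that would aromatise the furan; methanolysis finally cleaves the trifluoroacetate.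

Step 7
Reactants: 13 1-[4-(benzyloxy)-2-hydroxyphenyl]ethan-1-one
Product: 14 1-[4-(benzyloxy)-2-(methoxymethoxy)phenyl]ethan-1-one
Conditions: NaH, MeOCH2Cl, DMF, 0 °C
Reagents that add atoms: chloromethyl methyl ether, COCCl
Why: Williamson-type O-alkylation of the sodium phenoxide; NaH is used because the phenol is hydrogen-bonded to the ketone, and the acetal is stable to the bases of steps 8 and 9.

Step 8
Reactants: 14 1-[4-(benzyloxy)-2-(methoxymethoxy)phenyl]ethan-1-one; 1 3,4,5-tris(benzyloxy)benzaldehyde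
Product: 15 (2E)-1-[4-(benzyloxy)-2-(methoxymethoxy)phenyl]-3-[3,4,5-tris(benzyloxy)phenyl]prop-2-en-1-one
Conditions: KOH, EtOH–THF, rt
Reagents that add atoms: none
Why: Claisen–Schmidt condensation with a non-enolisable aldehyde should give the (E)-chalcone after E1cB dehydration, the acetal on the ortho oxygen preventing cyclisation to a flavanone.

Step 9
Reactants: 15 (2E)-1-[4-(benzyloxy)-2-(methoxymethoxy)phenyl]-3-[3,4,5-tris(benzyloxy)phenyl]prop-2-en-1-one
Product: 16 [4-(benzyloxy)-2-(methoxymethoxy)phenyl]{(2R,3S)-3-[3,4,5-tris(benzyloxy)phenyl]oxiran-2-yl}methanone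
Conditions: poly-L-leucine, urea·H2O2, DBU, THF, rt
Reagents that add atoms: urea–hydrogen peroxide (supplies the epoxide oxygen), NC(N)=O.OO
Why: Juliá–Colonna epoxidation (Weitz–Scheffer addition of hydroperoxide to the enone held by the helical poly-L-leucine), which should give the (2R,3S)-trans-epoxy ketone and with it C3 and, after inversion in step 10, C2 of the robinetinidol unit.

Step 10
Reactants: 16 [4-(benzyloxy)-2-(methoxymethoxy)phenyl]{(2R,3S)-3-[3,4,5-tris(benzyloxy)phenyl]oxiran-2-yl}methanone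
Product: 18 (2R,3R)-7-(benzyloxy)-3-hydroxy-2-[3,4,5-tris(benzyloxy)phenyl]-2,3-dihydro-4H-chromen-4-one, via free epoxy phenol 17 (not isolated)
Conditions: HCl (conc.), MeOH–THF, 50 °C
Reagents that add atoms: none
Why: Acidic methanol removes the acetal and the freed phenol should open the protonated epoxide at the benzylic carbon (6-endo-tet, inversion), giving the 2,3-trans dihydroflavonol, which is also the thermodynamically preferred isomer.

Step 11
Reactants: 18 (2R,3R)-7-(benzyloxy)-3-hydroxy-2-[3,4,5-tris(benzyloxy)phenyl]-2,3-dihydro-4H-chromen-4-one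
Product: 19 (2R,3S,4R)-7-(benzyloxy)-2-[3,4,5-tris(benzyloxy)phenyl]-3,4-dihydro-2H-chromene-3,4-diol (2,3-trans-3,4-trans)
Conditions: NaBH4, MeOH–THF, 0 °C
Reagents that add atoms: none
Why: Hydride reduction of the 4-ketone; axial delivery by the small reagent should give the equatorial 4-alcohol (3,4-trans), and the C4 configuration is in any case erased in step 13.

Step 12
Reactants: 19 (2R,3S,4R)-7-(benzyloxy)-2-[3,4,5-tris(benzyloxy)phenyl]-3,4-dihydro-2H-chromene-3,4-diol
Product: 20 (2R,3R,4R)-7-(benzyloxy)-2-[3,4,5-tris(benzyloxy)phenyl]-3,4-dihydro-2H-chromene-3,4-diyl diacetate (same 2,3-trans-3,4-trans geometry; the C3 descriptor changes by priority only)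
Conditions: Ac2O, pyridine, DMAP (cat.), rt
Reagents that add atoms: acetic anhydride, CC(=O)OC(C)=O
Why: DMAP-catalysed acylation of both alcohols makes the 4-acetate the leaving group and the 3-acetate the participating group for step 13.

Step 13
Reactants: 12 (2R,3S)-5,7-bis(benzyloxy)-2-[3,4,5-tris(benzyloxy)phenyl]-3,4-dihydro-2H-chromen-3-ol; 20 (2R,3R,4R)-7-(benzyloxy)-2-[3,4,5-tris(benzyloxy)phenyl]-3,4-dihydro-2H-chromene-3,4-diyl diacetate
Product: 22 (2R,3S,4S)-7-(benzyloxy)-4-{(2R,3S)-5,7-bis(benzyloxy)-3-hydroxy-2-[3,4,5-tris(benzyloxy)phenyl]-3,4-dihydro-2H-chromen-8-yl}-2-[3,4,5-tris(benzyloxy)phenyl]-3,4-dihydro-2H-chromen-3-yl acetate, via bridged acetoxonium triflate 21 (not isolated)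
Conditions: 12 (3 equiv), Me3SiOSO2CF3 (0.3 equiv), CH2Cl2, −78 to −30 °C
Reagents that add atoms: none
Why: Lewis acid-mediated SN1 Friedel–Crafts arylation at C4: the benzylic 4-acetate ionises to a cation stabilised by O1 and the 7-benzyloxy group, the 3-acetate bridges it on the face cis to O3, and C8 of 12 (the most nucleophilic and least hindered position of ring D) should attack trans to the C3 oxygen, setting the 4α (3,4-trans, 4S) interflavan bond.

Step 14
Reactants: 22 the 3-O-acetyl nona-O-benzyl dimer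
Product: 23 (2R,3S,4S)-7-(benzyloxy)-4-{(2R,3S)-5,7-bis(benzyloxy)-3-hydroxy-2-[3,4,5-tris(benzyloxy)phenyl]-3,4-dihydro-2H-chromen-8-yl}-2-[3,4,5-tris(benzyloxy)phenyl]-3,4-dihydro-2H-chromen-3-ol
Conditions: K2CO3, MeOH–THF, rt
Reagents that add atoms: none
Why: Base-catalysed transesterification removes the acetate without touching benzyl ethers or stereocentres, and it is placed before debenzylation because the free polyphenol is sensitive to base and air.

Step 15
Reactants: 23 the nona-O-benzyl dimer diol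
Product: 24 robinetinidol-(4α,8)-gallocatechin
Conditions: H2 (1 atm), Pd(OH)2/C, THF–MeOH, rt
Reagents that add atoms: none
Why: Catalytic hydrogenolysis of the nine benzyl ethers under mild conditions should leave the benzylic C2–O1 and C4–C8 bonds intact.

Compound list
1 | 3,4,5-tris(benzyloxy)benzaldehyde | O=Cc1cc(OCc2ccccc2)c(OCc2ccccc2)c(OCc2ccccc2)c1 | starting material
2 | rac-1-[3,4,5-tris(benzyloxy)phenyl]prop-2-en-1-ol | C=CC(O)c1cc(OCc2ccccc2)c(OCc2ccccc2)c(OCc2ccccc2)c1 | intermediate
3 | 3,5-bis(benzyloxy)phenol | Oc1cc(OCc2ccccc2)cc(OCc2ccccc2)c1 | starting material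
4 | 3,5-bis(benzyloxy)-2-{(2E)-3-[3,4,5-tris(benzyloxy)phenyl]prop-2-en-1-yl}phenol | Oc1cc(OCc2ccccc2)cc(OCc2ccccc2)c1C/C=C/c1cc(OCc2ccccc2)c(OCc2ccccc2)c(OCc2ccccc2)c1 | intermediate
5 | triisopropylsilyl ether of 4 | CC(C)[Si](Oc1cc(OCc2ccccc2)cc(OCc2ccccc2)c1C/C=C/c1cc(OCc2ccccc2)c(OCc2ccccc2)c(OCc2ccccc2)c1)(C(C)C)C(C)C | intermediate
6 | (2S,3S)-2-{[2,4-bis(benzyloxy)-6-(triisopropylsilyloxy)phenyl]methyl}-3-[3,4,5-tris(benzyloxy)phenyl]oxirane | CC(C)[Si](Oc1cc(OCc2ccccc2)cc(OCc2ccccc2)c1C[C@@H]1O[C@H]1c1cc(OCc2ccccc2)c(OCc2ccccc2)c(OCc2ccccc2)c1)(C(C)C)C(C)C | intermediate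
7 | tetrabutylammonium 3,5-bis(benzyloxy)-2-({(2S,3S)-3-[3,4,5-tris(benzyloxy)phenyl]oxiran-2-yl}methyl)phenolate (step 5, not isolated) | CCCC[N+](CCCC)(CCCC)CCCC.[O-]c1cc(OCc2ccccc2)cc(OCc2ccccc2)c1C[C@@H]1O[C@H]1c1cc(OCc2ccccc2)c(OCc2ccccc2)c(OCc2ccccc2)c1 | intermediate
8 | (S)-[(2R)-4,6-bis(benzyloxy)-2,3-dihydro-1-benzofuran-2-yl][3,4,5-tris(benzyloxy)phenyl]methanol | c1ccccc1COc1cc(OCc3ccccc3)c2c(c1)O[C@H](C2)[C@@H](O)c1cc(OCc2ccccc2)c(OCc2ccccc2)c(OCc2ccccc2)c1 | intermediate
9 | (S)-[(2R)-4,6-bis(benzyloxy)-2,3-dihydro-1-benzofuran-2-yl][3,4,5-tris(benzyloxy)phenyl]methyl trifluoroacetate (step 6, not isolated) | c1ccccc1COc1cc(OCc3ccccc3)c2c(c1)O[C@H](C2)[C@@H](OC(=O)C(F)(F)F)c1cc(OCc2ccccc2)c(OCc2ccccc2)c(OCc2ccccc2)c1 | intermediate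
10 | trans aryloxiranium ion, trifluoroacetate salt: the ring oxygen of 9 bonded to C2 of the furan ring (R) and to the benzylic carbon (R), aryl group and ring CH2 trans on the three-membered ring (step 6, not isolated) | c1ccccc1COc1cc(OCc3ccccc3)c2c(c1)[O+]1[C@H](C2)[C@H]1c1cc(OCc2ccccc2)c(OCc2ccccc2)c(OCc2ccccc2)c1.[O-]C(=O)C(F)(F)F | intermediate
11 | (2R,3S)-5,7-bis(benzyloxy)-2-[3,4,5-tris(benzyloxy)phenyl]-3,4-dihydro-2H-chromen-3-yl trifluoroacetate (step 6, not isolated) | c1ccccc1COc1cc(OCc3ccccc3)c2c(c1)O[C@H](c1cc(OCc3ccccc3)c(OCc3ccccc3)c(OCc3ccccc3)c1)[C@@H](OC(=O)C(F)(F)F)C2 | intermediate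
12 | (2R,3S)-5,7-bis(benzyloxy)-2-[3,4,5-tris(benzyloxy)phenyl]-3,4-dihydro-2H-chromen-3-ol (penta-O-benzylgallocatechin) | c1ccccc1COc1cc(OCc3ccccc3)c2c(c1)O[C@H](c1cc(OCc3ccccc3)c(OCc3ccccc3)c(OCc3ccccc3)c1)[C@@H](O)C2 | intermediate
13 | 1-[4-(benzyloxy)-2-hydroxyphenyl]ethan-1-one | CC(=O)c1ccc(OCc2ccccc2)cc1O | starting material
14 | 1-[4-(benzyloxy)-2-(methoxymethoxy)phenyl]ethan-1-one | CC(=O)c1ccc(OCc2ccccc2)cc1OCOC | intermediate
15 | (2E)-1-[4-(benzyloxy)-2-(methoxymethoxy)phenyl]-3-[3,4,5-tris(benzyloxy)phenyl]prop-2-en-1-one | COCOc1cc(OCc2ccccc2)ccc1C(=O)/C=C/c1cc(OCc2ccccc2)c(OCc2ccccc2)c(OCc2ccccc2)c1 | intermediate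
16 | [4-(benzyloxy)-2-(methoxymethoxy)phenyl]{(2R,3S)-3-[3,4,5-tris(benzyloxy)phenyl]oxiran-2-yl}methanone | COCOc1cc(OCc2ccccc2)ccc1C(=O)[C@@H]1O[C@H]1c1cc(OCc2ccccc2)c(OCc2ccccc2)c(OCc2ccccc2)c1 | intermediate
17 | [4-(benzyloxy)-2-hydroxyphenyl]{(2R,3S)-3-[3,4,5-tris(benzyloxy)phenyl]oxiran-2-yl}methanone (step 10, not isolated) | Oc1cc(OCc2ccccc2)ccc1C(=O)[C@@H]1O[C@H]1c1cc(OCc2ccccc2)c(OCc2ccccc2)c(OCc2ccccc2)c1 | intermediate
18 | (2R,3R)-7-(benzyloxy)-3-hydroxy-2-[3,4,5-tris(benzyloxy)phenyl]-2,3-dihydro-4H-chromen-4-one | O=C1c2ccc(OCc3ccccc3)cc2O[C@H](c2cc(OCc3ccccc3)c(OCc3ccccc3)c(OCc3ccccc3)c2)[C@H]1O | intermediate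
19 | (2R,3S,4R)-7-(benzyloxy)-2-[3,4,5-tris(benzyloxy)phenyl]-3,4-dihydro-2H-chromene-3,4-diol | O[C@@H]1c2ccc(OCc3ccccc3)cc2O[C@H](c2cc(OCc3ccccc3)c(OCc3ccccc3)c(OCc3ccccc3)c2)[C@H]1O | intermediate
20 | (2R,3R,4R)-7-(benzyloxy)-2-[3,4,5-tris(benzyloxy)phenyl]-3,4-dihydro-2H-chromene-3,4-diyl diacetate | CC(=O)O[C@@H]1c2ccc(OCc3ccccc3)cc2O[C@H](c2cc(OCc3ccccc3)c(OCc3ccccc3)c(OCc3ccccc3)c2)[C@H]1OC(C)=O | intermediate
21 | acetoxonium (2-methyl-1,3-dioxolan-2-ylium) ion cis-fused across C3–C4 of the upper flavan, C2 and C3 as in 20, triflate salt (step 13, not isolated) | CC1=[O+][C@H]2c3ccc(OCc4ccccc4)cc3O[C@H](c3cc(OCc4ccccc4)c(OCc4ccccc4)c(OCc4ccccc4)c3)[C@H]2O1.[O-]S(=O)(=O)C(F)(F)F | intermediate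
22 | (2R,3S,4S)-7-(benzyloxy)-4-{(2R,3S)-5,7-bis(benzyloxy)-3-hydroxy-2-[3,4,5-tris(benzyloxy)phenyl]-3,4-dihydro-2H-chromen-8-yl}-2-[3,4,5-tris(benzyloxy)phenyl]-3,4-dihydro-2H-chromen-3-yl acetate | c1ccccc1COc1ccc2c(c1)O[C@H](c1cc(OCc3ccccc3)c(OCc3ccccc3)c(OCc3ccccc3)c1)[C@@H](OC(C)=O)[C@@H]2c1c(OCc3ccccc3)cc(OCc3ccccc3)c2c1O[C@H](c1cc(OCc3ccccc3)c(OCc3ccccc3)c(OCc3ccccc3)c1)[C@@H](O)C2 | intermediate
23 | (2R,3S,4S)-7-(benzyloxy)-4-{(2R,3S)-5,7-bis(benzyloxy)-3-hydroxy-2-[3,4,5-tris(benzyloxy)phenyl]-3,4-dihydro-2H-chromen-8-yl}-2-[3,4,5-tris(benzyloxy)phenyl]-3,4-dihydro-2H-chromen-3-ol | c1ccccc1COc1ccc2c(c1)O[C@H](c1cc(OCc3ccccc3)c(OCc3ccccc3)c(OCc3ccccc3)c1)[C@@H](O)[C@@H]2c1c(OCc3ccccc3)cc(OCc3ccccc3)c2c1O[C@H](c1cc(OCc3ccccc3)c(OCc3ccccc3)c(OCc3ccccc3)c1)[C@@H](O)C2 | intermediate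
24 | robinetinidol-(4α,8)-gallocatechin | Oc1ccc2c(c1)O[C@H](c1cc(O)c(O)c(O)c1)[C@@H](O)[C@@H]2c1c(O)cc(O)c2c1O[C@H](c1cc(O)c(O)c(O)c1)[C@@H](O)C2 | target

Total step count: 15. Longest linear sequence: 9 steps (steps 1 to 6, then 13 to 15; the branch of steps 7 to 12 is equally long).

Steps most likely to fail

Step 6 (proposed new method). The trifluoroacetate may not reach equilibrium, so that the oxiranium ion keeps being captured at the benzylic carbon. The ion may also leak away by a hydride shift followed by aromatisation of the furan ring, or alkylate ring D of a second molecule. The fallback uses known chemistry and closes the pyran directly instead of enlarging the furan ring. It sets out from epoxide 6: desilylation under buffered, non-basic conditions (Bu4NF/AcOH, THF, −20 °C) should give the free epoxy phenol F1 without cyclisation. A catalytic sulfonic acid (camphorsulfonic acid, CH2Cl2, −20 °C) should then make the phenol open the protonated epoxide at the benzylic carbon with inversion (6-endo-tet), the established acid-mediated closure of trans-flavan-3-ols. This gives 12, where the route is rejoined.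

Step 13. The cation may be attacked through C6 instead of C8 of ring D or from the face cis to the C3 oxygen. The product may react again and grow to trimers, or the 3-OH of 12 may add to the acetoxonium carbon.

Step 10. Acidic opening of the epoxy ketone may run through a free benzylic cation, with 1,2-aryl migration, capture by chloride or methanol and loss of configuration at C2.

Further compounds
F1 | step 6 | 3,5-bis(benzyloxy)-2-({(2S,3S)-3-[3,4,5-tris(benzyloxy)phenyl]oxiran-2-yl}methyl)phenol | Oc1cc(OCc2ccccc2)cc(OCc2ccccc2)c1C[C@@H]1O[C@H]1c1cc(OCc2ccccc2)c(OCc2ccccc2)c(OCc2ccccc2)c1
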